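**Plan**

1. Retrosynthesis cuts, in this order: the C4 carbinol of the terminal unit L (back to the ketone) and all O-protecting groups; O1–C2 and C4a–C4 of ring C of unit L; the C4(M)–C6(L) bond; O1–C2 and C4a–C4 of unit M; the C4(U)–C6(M) bond; O1–C2 and C4a–C4 of unit U.
2. Forward, one annulation (aryl O,C-dianion plus one trans-epoxy amide) builds ring C three times: on a bromophenol (U), on the bromoresorcinol ring attached to C4(U) (M), and on the bromophenol ring attached to C4(M) (L, the key step). The two interflavan bonds are Friedel–Crafts alkylations in between.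
3. What makes the event possible: ring A of each unit is a resorcinol in which O1 and C4a are ortho neighbours, so with Li in place of Br at C4a it is an O,C-1,3-dinucleophile. C2–C3–C4 with catechol ring B is a C6–C3 unit available as a 1,3-dielectrophile (acyl C4, benzylic epoxide C2 activated by the para oxygen of ring B).
4. Stereochemistry: C2 and C3 of all three units come from one catalytic asymmetric epoxidation (C3 retained, C2 by inversion). C4(U) is set 4β by delivering the arene from O3 over a Si(i-Pr)2 tether, C4(M) 4α by participation of a 3-O-acetyl group, and C4(L) by borohydride reduction of the 2,3-trans flavanonol.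
5. Helpers and their removal: Br marks C4a and blocks the competing arene position (lost in each annulation); the silylene ring is first the tether and then protects O3(U)/O7(M) (step 13); benzyl ethers (step 14); ketone level at C4(L) (step 15).

Key step: step 12

Remark: 1, 2, 5 and 11 are taken as catalogue compounds, and t-BuLi is assumed to exchange a bromine ortho to a lithium phenolate at −78 °C faster than it attacks benzyl ethers or the aryloxysilane.

Naming: U, M, L are the upper, middle and terminal flavan units, with flavan numbering throughout. All 2-aryl groups are α (2R) and all 3-oxygens β, so 4α means trans and 4β means cis to O3.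

**Route**

Step 1
Reactants: 1 3,4-bis(benzyloxy)benzaldehyde; 2 diethyl [2-(morpholin-4-yl)-2-oxoethyl]phosphonate
Product: 3 (E)-3-[3,4-bis(benzyloxy)phenyl]-1-(morpholin-4-yl)prop-2-en-1-one
Conditions: NaH, THF, 0 °C → rt
Reagents that add atoms: none
Why: Horner–Wadsworth–Emmons olefination of an aromatic aldehyde with a stabilised amide phosphonate should give the (E)-enamide under thermodynamic control.

Step 2
Reactants: 3 (E)-enamide
Product: 4 [(2R,3S)-3-[3,4-bis(benzyloxy)phenyl]oxiran-2-yl](morpholin-4-yl)methanone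
Conditions: Sm(O-i-Pr)3 (10 mol %), (S)-BINOL (10 mol %), Ph3As=O (10 mol %), t-BuOOH, 4 Å MS, THF, rt
Reagents that add atoms: tert-butyl hydroperoxide CC(C)(C)OO
Why: Lanthanide–BINOL-catalysed nucleophilic (Weitz–Scheffer-type) epoxidation of an α,β-unsaturated morpholine amide should give the trans-epoxide with both centres set by the ligand as 2R,3S (the ligand antipode is exchanged should the sense prove opposite).

Step 3
Reactants: 5 5-(benzyloxy)-2-bromophenol; 4 epoxy amide
Product: 8 (2R,3R)-7-(benzyloxy)-2-[3,4-bis(benzyloxy)phenyl]-3-hydroxychroman-4-one (tri-O-benzylfustin; unit U), via dilithio phenolate 6 (not isolated), via hydroxyaryl epoxy ketone 7 (not isolated)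
Conditions: n-BuLi (1.0 equiv), THF, −78 °C; t-BuLi (2.0 equiv), −78 °C; 4 (1.2 equiv), −78 → 0 °C; AcOH
Reagents that add atoms: none
Why: Proposed new method: bromine–lithium exchange on the lithium phenolate gives the O,C-dianion 6, whose aryl carbon acylates the morpholine amide (C4a–C4) to give, after collapse of the adduct on warming, the phenolate of epoxy ketone 7, which opens the epoxide at the benzylic carbon (6-endo-tet, inversion; O1–C2) to the 2,3-trans flavanonol with C3 untouched, the closest known reactions being the acylation of aryllithiums by morpholine or Weinreb amides and the base-induced cyclisation of 2'-hydroxychalcone epoxides to dihydroflavonols.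

Step 4
Reactants: 8 tri-O-benzylfustin
Product: 10 (2R,3S,4R)-7-(benzyloxy)-2-[3,4-bis(benzyloxy)phenyl]-4-methoxychroman-3-ol, via trans-diol 9 (not isolated)
Conditions: NaBH4, THF/MeOH, 0 °C; aqueous work-up; crude 9 in MeOH, CSA (cat.), rt
Reagents that add atoms: methanol CO
Why: Borohydride reduction of a 2,3-trans flavanonol should give the 3,4-trans diol by axial hydride delivery, and acid-catalysed SN1 solvolysis of the benzylic, para-benzyloxy-activated C4 hydroxyl then leaves O3 as the only free hydroxyl (any 4β epimer is carried along, since C4 becomes planar in step 6).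

Step 5
Reactants: 10 4-O-methyl ether of unit U; 11 4-bromobenzene-1,3-diol
Product: 13 3-O-[(4-bromo-3-hydroxyphenoxy)diisopropylsilyl] ether of 10, via chlorosilyl ether 12 (not isolated)
Conditions: i-Pr2SiCl2 (1.5 equiv), imidazole, DMF, 0 °C; then 11 (4 equiv), rt
Reagents that add atoms: dichlorodiisopropylsilane CC(C)[Si](Cl)(Cl)C(C)C
Why: Sequential substitution of the two Si–Cl bonds (temporary silicon tether formation), first by the secondary 3-OH and then by the less hindered hydroxyl of 11 (para to bromine), should join the two partners through O–Si–O, any regioisomeric silyl ether being removed by chromatography.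

Step 6
Reactants: 13 tethered aryloxysilane
Product: 14 U–aryl silylene (4β-aryl; cis-fused seven-membered O–Si–O ring; bromophenol terminus)
Conditions: Me3SiOTf (0.2 equiv), 4 Å MS, CH2Cl2 (0.005 M), −78 → −30 °C; Et3N
Reagents that add atoms: none
Why: Lewis-acid ionisation of the 4-methoxy group gives the C4 benzylic cation, which is trapped by intramolecular Friedel–Crafts alkylation at the arene carbon ortho to the silyloxy and para to the free hydroxyl group, and delivery from the β-oriented O3 through the short tether should close a cis-fused seven-membered ring and so set the 4β (3,4-cis) configuration.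

Step 7
Reactants: 14 U–aryl silylene; 4 epoxy amide
Product: 17 U–M flavanonol (ring C of unit M closed; 2,3-trans; silylene retained), via dilithio species 15 (not isolated), via epoxy ketone 16 (not isolated)
Conditions: n-BuLi (1.0 equiv), THF, −78 °C; t-BuLi (2.0 equiv), −78 °C; 4 (1.2 equiv), −78 → 0 °C; AcOH
Reagents that add atoms: none
Why: Proposed new method: as in step 3, bromine–lithium exchange next to the lithium phenolate gives the O,C-dianion 15, which acylates the morpholine amide (C4a–C4 of unit M) and, after collapse to the phenolate of 16, opens the epoxide at the benzylic carbon (6-endo-tet, inversion) to the 2,3-trans flavanonol, the closest known reactions being aryllithium acylation by morpholine amides and the cyclisation of 2'-hydroxychalcone epoxides.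

Step 8
Reactants: 17 U–M flavanonol
Product: 18 U–M 3,4-trans-diol
Conditions: NaBH4, THF/EtOH, 0 °C
Reagents that add atoms: none
Why: Sodium borohydride reduction of the 2,3-trans flavanonol should give the 3,4-trans diol by axial hydride attack, which supplies the C4 leaving group of unit M.

Step 9
Reactants: 18 U–M 3,4-trans-diol
Product: 19 U–M 3,4-di-O-acetate
Conditions: Ac2O, pyridine, DMAP (cat.), CH2Cl2, rt
Reagents that add atoms: acetic anhydride CC(=O)OC(C)=O
Why: DMAP-catalysed acetylation of both secondary hydroxyls installs the leaving group at C4 and the participating ester at O3 of unit M.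

Step 10
Reactants: 19 U–M 3,4-di-O-acetate; 5 5-(benzyloxy)-2-bromophenol
Product: 20 U–M–aryl acetate (4α-aryl on unit M; 3-O-acetyl; bromophenol terminus)
Conditions: 5 (3 equiv), Me3SiOTf (0.2 equiv), 4 Å MS, CH2Cl2, −78 → −30 °C
Reagents that add atoms: none
Why: Lewis-acid-promoted Friedel–Crafts alkylation in which loss of the 4-acetate gives a cation bridged on the β face by the 3-O-acetyl group (anchimeric assistance), so that 5 should attack from the α face through its carbon para to OH (the site ortho to OH and para to OBn being blocked by Br) and make the 4α (3,4-trans) bond.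

Step 11
Reactants: 20 U–M–aryl acetate
Product: 21 U–M–aryl bromophenol (3-OH of unit M free)
Conditions: i-Bu2AlH (4 equiv), CH2Cl2, −78 °C; aq. KNaC4H4O6
Reagents that add atoms: none
Why: Reductive ester cleavage by i-Bu2AlH frees O3 of unit M without nucleophilic attack on the aryloxysilane or the aryl bromide.

Step 12
Reactants: 21 U–M–aryl bromophenol; 4 epoxy amide
Product: 24 protected U–M–L flavanonol (ring C of unit L closed; 2,3-trans; C4 ketone), via trilithio species 22 (not isolated), via epoxy ketone 23 (not isolated)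
Conditions: n-BuLi (2.0 equiv), THF, −78 °C; t-BuLi (2.0 equiv), −78 °C; 4 (1.3 equiv), −78 → 0 °C; AcOH
Reagents that add atoms: none
Why: Proposed new method: deprotonation of both hydroxyls and bromine–lithium exchange turn ring A of unit L into an O,C-dilithio 1,3-dinucleophile (22), whose C4a carbanion attacks the morpholine amide of 4 to make C4a–C4, the adduct collapsing on warming to the phenolate of aryl epoxy ketone 23. The ortho phenolate then opens the epoxide at the benzylic carbon to make O1–C2; the closest known reactions are the acylation of aryllithiums by morpholine or Weinreb amides and the base-induced cyclisation of 2'-hydroxychalcone epoxides to dihydroflavonols. Ring C of unit L is closed by a 6-endo-tet epoxide opening, its C–C bond having been made intermolecularly. C3 is carried over unchanged from the epoxide (reagent control from step 2), and C2 is set by inversion at the benzylic epoxide carbon, which gives the 2,3-trans diequatorial arrangement that is also the more stable one. The step needs site selectivity for C4a (secured by the bromine), preference of the aryllithium for the amide carbonyl over the epoxide (secured at −78 °C by the activated amide), and 6-endo over 5-exo opening (secured by the para-benzyloxy group of ring B, which activates C2, and by the unsubstituted C5 position).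

Step 13
Reactants: 24 protected U–M–L flavanonol
Product: 25 octa-O-benzyl U–M–L flavanonol (3-OH of U and 7-OH of M free)
Conditions: HF·pyridine, THF/pyridine, 0 °C → rt
Reagents that add atoms: none
Why: Fluorodesilylation cleaves both Si–O bonds of the diisopropylsilylene ring while benzyl ethers and the flavanonol are untouched, and no acid-labile C4 carbinol is present at this stage.

Step 14
Reactants: 25 octa-O-benzyl U–M–L flavanonol
Product: 26 fisetinidol-(4β→6)-fisetinidol-(4α→6)-fustin
Conditions: H2 (1 atm), Pd(OH)2/C, THF/MeOH, rt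
Reagents that add atoms: none
Why: Hydrogenolysis of the eight benzyl ethers is run while C4 of unit L is still a conjugated ketone, so that no benzylic carbinol is exposed to the catalyst.

Step 15
Reactants: 26 fisetinidol-(4β→6)-fisetinidol-(4α→6)-fustin
Product: 27 fisetinidol-(4β→6)-fisetinidol-(4α→6)-(2R,3S,4R)-flavan-3,3',4,4',7-pentol (target)
Conditions: NaBH4, EtOH, 0 °C → rt; AcOH to pH 5–6
Reagents that add atoms: none
Why: Borohydride reduction of the free phenolic 2,3-trans flavanonol should proceed by axial hydride delivery to the 3,4-trans (4R) diol, the established course of flavanonol to flavan-3,4-diol reductions, which sets the last stereocentre.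

**Compound list**

1 | 3,4-bis(benzyloxy)benzaldehyde | O=Cc1ccc(OCc2ccccc2)c(OCc2ccccc2)c1 | starting material
2 | diethyl [2-(morpholin-4-yl)-2-oxoethyl]phosphonate | CCOP(=O)(OCC)CC(=O)N1CCOCC1 | starting material
3 | (E)-3-[3,4-bis(benzyloxy)phenyl]-1-(morpholin-4-yl)prop-2-en-1-one | O=C(/C=C/c1ccc(OCc2ccccc2)c(OCc2ccccc2)c1)N1CCOCC1 | intermediate
4 | [(2R,3S)-3-[3,4-bis(benzyloxy)phenyl]oxiran-2-yl](morpholin-4-yl)methanone (trans-epoxy amide) | O=C(N1CCOCC1)[C@@H]1O[C@H]1c1ccc(OCc2ccccc2)c(OCc2ccccc2)c1 | intermediate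
5 | 5-(benzyloxy)-2-bromophenol | Oc1cc(OCc2ccccc2)ccc1Br | starting material
6 | dilithio phenolate: lithium 5-(benzyloxy)-2-lithiophenolate | [Li]Oc1cc(OCc2ccccc2)ccc1[Li] | intermediate
7 | hydroxyaryl epoxy ketone: [4-(benzyloxy)-2-hydroxyphenyl][(2R,3S)-3-[3,4-bis(benzyloxy)phenyl]oxiran-2-yl]methanone (formed as its lithium phenolate) | O=C(c1ccc(OCc2ccccc2)cc1O)[C@@H]1O[C@H]1c1ccc(OCc2ccccc2)c(OCc2ccccc2)c1 | intermediate
8 | (2R,3R)-7-(benzyloxy)-2-[3,4-bis(benzyloxy)phenyl]-3-hydroxychroman-4-one (tri-O-benzylfustin; unit U) | O=C1c2ccc(OCc3ccccc3)cc2O[C@H](c2ccc(OCc3ccccc3)c(OCc3ccccc3)c2)[C@H]1O | intermediate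
9 | trans-diol: (2R,3S,4R)-7-(benzyloxy)-2-[3,4-bis(benzyloxy)phenyl]chromane-3,4-diol | c1cc2c(cc1OCc1ccccc1)O[C@H](c1ccc(OCc3ccccc3)c(OCc3ccccc3)c1)[C@@H](O)[C@@H]2O | intermediate
10 | (2R,3S,4R)-7-(benzyloxy)-2-[3,4-bis(benzyloxy)phenyl]-4-methoxychroman-3-ol (4α epimer shown) | c1cc2c(cc1OCc1ccccc1)O[C@H](c1ccc(OCc3ccccc3)c(OCc3ccccc3)c1)[C@@H](O)[C@@H]2OC | intermediate
11 | 4-bromobenzene-1,3-diol (4-bromoresorcinol) | Oc1ccc(Br)c(O)c1 | starting material
12 | chlorosilyl ether: 3-O-[chloro(diisopropyl)silyl] ether of 10 | c1cc2c(cc1OCc1ccccc1)O[C@H](c1ccc(OCc3ccccc3)c(OCc3ccccc3)c1)[C@@H](O[Si](Cl)(C(C)C)C(C)C)[C@@H]2OC | intermediate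
13 | tethered aryloxysilane: 3-O-[(4-bromo-3-hydroxyphenoxy)diisopropylsilyl] ether of 10 | c1cc2c(cc1OCc1ccccc1)O[C@H](c1ccc(OCc3ccccc3)c(OCc3ccccc3)c1)[C@@H](O[Si](C(C)C)(C(C)C)Oc1ccc(Br)c(O)c1)[C@@H]2OC | intermediate
14 | U–aryl silylene: tri-O-benzyl unit U whose C4β carries a 5-bromo-4-hydroxy-2-oxyphenyl ring, the 2-oxygen of that ring tied to O3 by Si(i-Pr)2 in a cis-fused seven-membered ring | c1cc2c(cc1OCc1ccccc1)O[C@H](c1ccc(OCc3ccccc3)c(OCc3ccccc3)c1)[C@H]3O[Si](C(C)C)(C(C)C)Oc4cc(O)c(Br)cc4[C@H]32 | intermediate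
15 | dilithio species: 14 with OLi in place of OH and Li in place of Br | c1cc2c(cc1OCc1ccccc1)O[C@H](c1ccc(OCc3ccccc3)c(OCc3ccccc3)c1)[C@H]3O[Si](C(C)C)(C(C)C)Oc4cc(O[Li])c([Li])cc4[C@H]32 | intermediate
16 | epoxy ketone: 14 with the (2R,3S)-3-[3,4-bis(benzyloxy)phenyl]oxirane-2-carbonyl group in place of Br (formed as its lithium phenolate) | c1cc2c(cc1OCc1ccccc1)O[C@H](c1ccc(OCc3ccccc3)c(OCc3ccccc3)c1)[C@H]3O[Si](C(C)C)(C(C)C)Oc4cc(O)c(C(=O)[C@@H]5O[C@H]5c5ccc(OCc6ccccc6)c(OCc6ccccc6)c5)cc4[C@H]32 | intermediate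
17 | U–M flavanonol: unit M as (2R,3R)-2-[3,4-bis(benzyloxy)phenyl]-3-hydroxychroman-4-one joined at C6 to C4β of unit U, O7(M) and O3(U) bridged by Si(i-Pr)2 | c1cc2c(cc1OCc1ccccc1)O[C@H](c1ccc(OCc3ccccc3)c(OCc3ccccc3)c1)[C@H]3O[Si](C(C)C)(C(C)C)Oc4cc5c(cc4[C@H]32)C(=O)[C@H](O)[C@@H](c4ccc(OCc6ccccc6)c(OCc6ccccc6)c4)O5 | intermediate
18 | U–M 3,4-trans-diol: 17 with C4(M) reduced to the 4α-carbinol | c1cc2c(cc1OCc1ccccc1)O[C@H](c1ccc(OCc3ccccc3)c(OCc3ccccc3)c1)[C@H]3O[Si](C(C)C)(C(C)C)Oc4cc5c(cc4[C@H]32)[C@@H](O)[C@H](O)[C@@H](c4ccc(OCc6ccccc6)c(OCc6ccccc6)c4)O5 | intermediate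
19 | U–M 3,4-di-O-acetate: diacetate of 18 | c1cc2c(cc1OCc1ccccc1)O[C@H](c1ccc(OCc3ccccc3)c(OCc3ccccc3)c1)[C@H]3O[Si](C(C)C)(C(C)C)Oc4cc5c(cc4[C@H]32)[C@@H](OC(C)=O)[C@H](OC(C)=O)[C@@H](c4ccc(OCc6ccccc6)c(OCc6ccccc6)c4)O5 | intermediate
20 | U–M–aryl acetate: unit M 3-O-acetate carrying at C4α a 2-(benzyloxy)-5-bromo-4-hydroxyphenyl ring | c1cc2c(cc1OCc1ccccc1)O[C@H](c1ccc(OCc3ccccc3)c(OCc3ccccc3)c1)[C@H]3O[Si](C(C)C)(C(C)C)Oc4cc5c(cc4[C@H]32)[C@@H](c7cc(Br)c(O)cc7OCc7ccccc7)[C@H](OC(C)=O)[C@@H](c4ccc(OCc6ccccc6)c(OCc6ccccc6)c4)O5 | intermediate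
21 | U–M–aryl bromophenol: 20 with free 3-OH on unit M | c1cc2c(cc1OCc1ccccc1)O[C@H](c1ccc(OCc3ccccc3)c(OCc3ccccc3)c1)[C@H]3O[Si](C(C)C)(C(C)C)Oc4cc5c(cc4[C@H]32)[C@@H](c7cc(Br)c(O)cc7OCc7ccccc7)[C@H](O)[C@@H](c4ccc(OCc6ccccc6)c(OCc6ccccc6)c4)O5 | intermediate
22 | trilithio species: 21 with OLi at both hydroxyls and Li in place of Br | c1cc2c(cc1OCc1ccccc1)O[C@H](c1ccc(OCc3ccccc3)c(OCc3ccccc3)c1)[C@H]3O[Si](C(C)C)(C(C)C)Oc4cc5c(cc4[C@H]32)[C@@H](c7cc([Li])c(O[Li])cc7OCc7ccccc7)[C@H](O[Li])[C@@H](c4ccc(OCc6ccccc6)c(OCc6ccccc6)c4)O5 | intermediate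
23 | epoxy ketone: 21 with the (2R,3S)-3-[3,4-bis(benzyloxy)phenyl]oxirane-2-carbonyl group in place of Br (formed as its lithium phenolate) | c1cc2c(cc1OCc1ccccc1)O[C@H](c1ccc(OCc3ccccc3)c(OCc3ccccc3)c1)[C@H]3O[Si](C(C)C)(C(C)C)Oc4cc5c(cc4[C@H]32)[C@@H](c7cc(C(=O)[C@@H]8O[C@H]8c8ccc(OCc9ccccc9)c(OCc9ccccc9)c8)c(O)cc7OCc7ccccc7)[C@H](O)[C@@H](c4ccc(OCc6ccccc6)c(OCc6ccccc6)c4)O5 | intermediate
24 | protected U–M–L flavanonol: unit L as (2R,3R)-7-(benzyloxy)-2-[3,4-bis(benzyloxy)phenyl]-3-hydroxychroman-4-one joined at C6 to C4α of unit M; silylene and benzyl ethers retained | c1cc2c(cc1OCc1ccccc1)O[C@H](c1ccc(OCc3ccccc3)c(OCc3ccccc3)c1)[C@H]3O[Si](C(C)C)(C(C)C)Oc4cc5c(cc4[C@H]32)[C@@H](c7cc8c(cc7OCc7ccccc7)O[C@H](c7ccc(OCc9ccccc9)c(OCc9ccccc9)c7)[C@@H](O)C8=O)[C@H](O)[C@@H](c4ccc(OCc6ccccc6)c(OCc6ccccc6)c4)O5 | intermediate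
25 | octa-O-benzyl U–M–L flavanonol: 24 without the silylene (3-OH of U and 7-OH of M free) | C(c1ccccc1)Oc1ccc2c(c1)O[C@H](c1ccc(OCc3ccccc3)c(OCc3ccccc3)c1)[C@@H](O)[C@H]2c1cc2c(cc1O)O[C@H](c1ccc(OCc3ccccc3)c(OCc3ccccc3)c1)[C@@H](O)[C@@H]2c1cc2c(cc1OCc1ccccc1)O[C@H](c1ccc(OCc3ccccc3)c(OCc3ccccc3)c1)[C@@H](O)C2=O | intermediate
26 | fisetinidol-(4β→6)-fisetinidol-(4α→6)-fustin (free phenols; unit L is the (2R,3R)-flavanonol) | Oc1ccc2c(c1)O[C@H](c1ccc(O)c(O)c1)[C@@H](O)[C@H]2c1cc2c(cc1O)O[C@H](c1ccc(O)c(O)c1)[C@@H](O)[C@@H]2c1cc2c(cc1O)O[C@H](c1ccc(O)c(O)c1)[C@@H](O)C2=O | intermediate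
27 | fisetinidol-(4β→6)-fisetinidol-(4α→6)-(2R,3S,4R)-flavan-3,3',4,4',7-pentol (CNP0255184.1) | Oc1ccc2c(c1)O[C@H](c1ccc(O)c(O)c1)[C@@H](O)[C@H]2c1cc2c(cc1O)O[C@H](c1ccc(O)c(O)c1)[C@@H](O)[C@@H]2c1cc2c(cc1O)O[C@H](c1ccc(O)c(O)c1)[C@@H](O)[C@@H]2O | target

**Step count and risks**

Total steps: 15. Longest linear sequence: 15 steps (1 → 3 → 4 → 8 → 10 → 13 → 14 → 17 → 18 → 19 → 20 → 21 → 24 → 25 → 26 → 27).

Steps most likely to fail:

1. Step 12 (Proposed new method). The aryllithium may attack the epoxide instead of the amide carbonyl, the trilithio species may be protonated before acylation, or the phenolate may open the epoxide in the 5-exo sense. The fallback reverses the order of bond formation with known reactions. It sets out from 21: the phenolate of 21 (Cs2CO3, DMF, 50 °C) opens epoxy amide 4 at the benzylic carbon with inversion to give the (2R,3R)-3-aryloxy-2-hydroxy amide, aryl ether F1. Parham cyclisation (n-BuLi, then t-BuLi, THF, −78 °C; bromine–lithium exchange and intramolecular acylation by the morpholine amide) then closes C4a–C4 and the route is rejoined at 24.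

2. Step 7 (Proposed new method). The same processes may interfere, and the organolithium may also cleave the aryloxysilane ring. The fallback sets out from 14: phenolate opening of 4 at the benzylic carbon (Cs2CO3, DMF, 50 °C) gives the aryl ether F2, and Parham cyclisation (n-BuLi, then t-BuLi, THF, −78 °C) returns to 17.

3. Step 3 (Proposed new method). Acylation may be slow on the aggregated dianion, or ring closure may fail to follow collapse of the adduct. The fallback is the chalcone route and sets out from 1. Purchased 1-[4-(benzyloxy)-2-hydroxyphenyl]ethanone is protected (MOMCl, i-Pr2NEt) as the methoxymethyl ether F3. Claisen–Schmidt condensation with 1 (KOH, EtOH) gives the chalcone F4. Juliá–Colonna epoxidation (poly-L-leucine, urea–H2O2, DBU, THF) gives the (2R,3S)-epoxy ketone F5. HCl in MeOH removes the methoxymethyl group, the freed phenol closes ring C at the benzylic carbon, and the route is rejoined at 8.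

Further compounds
F1 | step 12 | aryl ether: 21 with its phenolic oxygen bonded to C3 of (2R,3R)-3-[3,4-bis(benzyloxy)phenyl]-2-hydroxy-1-(morpholin-4-yl)propan-1-one | c1cc2c(cc1OCc1ccccc1)O[C@H](c1ccc(OCc3ccccc3)c(OCc3ccccc3)c1)[C@H]3O[Si](C(C)C)(C(C)C)Oc4cc5c(cc4[C@H]32)[C@@H](c7cc(Br)c(O[C@H](c8ccc(OCc9ccccc9)c(OCc9ccccc9)c8)[C@@H](O)C(=O)N8CCOCC8)cc7OCc7ccccc7)[C@H](O)[C@@H](c4ccc(OCc6ccccc6)c(OCc6ccccc6)c4)O5
F2 | step 7 | aryl ether: 14 with its phenolic oxygen bonded to C3 of (2R,3R)-3-[3,4-bis(benzyloxy)phenyl]-2-hydroxy-1-(morpholin-4-yl)propan-1-one | c1cc2c(cc1OCc1ccccc1)O[C@H](c1ccc(OCc3ccccc3)c(OCc3ccccc3)c1)[C@H]3O[Si](C(C)C)(C(C)C)Oc4cc(O[C@H](c5ccc(OCc6ccccc6)c(OCc6ccccc6)c5)[C@@H](O)C(=O)N5CCOCC5)c(Br)cc4[C@H]32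
F3 | step 3 | 1-[4-(benzyloxy)-2-(methoxymethoxy)phenyl]ethan-1-one | CC(=O)c1ccc(OCc2ccccc2)cc1OCOC
F4 | step 3 | (E)-1-[4-(benzyloxy)-2-(methoxymethoxy)phenyl]-3-[3,4-bis(benzyloxy)phenyl]prop-2-en-1-one | O=C(/C=C/c1ccc(OCc2ccccc2)c(OCc2ccccc2)c1)c1ccc(OCc2ccccc2)cc1OCOC
F5 | step 3 | [4-(benzyloxy)-2-(methoxymethoxy)phenyl][(2R,3S)-3-[3,4-bis(benzyloxy)phenyl]oxiran-2-yl]methanone | O=C(c1ccc(OCc2ccccc2)cc1OCOC)[C@@H]1O[C@H]1c1ccc(OCc2ccccc2)c(OCc2ccccc2)c1
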